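**Retrosynthetic overview**
1. End game on a preformed ring: 23 ⇐ oxidation of the C4 carbinol side chain ⇐ C2 enolate hydroxylation ⇐ C4 γ-aldol of a dione dianion ⇐ C2 prenylation of cyclooctane-1,3-dione 17.
2. Key disconnection, chosen over degrading a hyperforin-type bicyclo[3.3.1]nonane or closing the ring by RCM/Dieckmann: excise C2–C3 as a ketene. 17 ⇐ retro-aldol of 1-siloxybicyclo[4.2.0]octan-7-one 16 ⇐ dichloroketene + silyl enol ether 13.
3. 13 ⇐ anti cuprate addition (sets C5) to enone 10 ⇐ trans α'-prenylation (sets C8) of enone 8. C5, C6 and C8 are all set on a six-membered ring.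
4. 8 ⇐ β-methylation/re-oxidation of (R)-4-prenylcyclohexenone 6 ⇐ organocatalytic Michael (sets C6) and aldol condensation of 5-methylhex-4-enal + MVK.
5. Ring order: cyclohexene (step 3) → fused cyclobutanone (step 7) → cyclooctane by cleaving the shared bond (step 9).

Assumption: C4–H lies between two carbonyls and is configurationally labile, so the natural 4R centre is taken to be the thermodynamic epimer.
Convention: all eight-membered intermediates carry the target numbering (C1 C=O, C2, C3 C=O, C4, C5 quaternary, C6, C7, C8). prenyl = 3-methylbut-2-en-1-yl; homoprenyl = 4-methylpent-3-en-1-yl.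

**Step 1**
Reactants: 1 (2-methylbut-3-en-2-ol), 2 (ethyl vinyl ether)
Product: 3, 5-methylhex-4-enal
Conditions: 2 (excess), cat. H3PO4, sealed tube, 150 °C
Reagents that add atoms: ethyl vinyl ether, C=COCC (supplies the CH2–CHO carbons)
Why: Acid-catalysed vinyl-ether exchange followed by Claisen [3,3] rearrangement of the tertiary allyl vinyl ether gives the γ,δ-unsaturated aldehyde, with no stereocentre formed.

**Step 2**
Reactants: 3, 4 (methyl vinyl ketone)
Product: 5, (2R)-5-methyl-2-(3-oxobutyl)hex-4-enal
Conditions: (R)-2-[methoxy(diphenyl)methyl]pyrrolidine (5 mol %), ethyl 3,4-dihydroxybenzoate (20 mol %), neat, 4 °C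
Reagents that add atoms: methyl vinyl ketone, CC(=O)C=C
Why: In this enamine-catalysed asymmetric Michael addition, MVK attacks the E-enamine on the face opposite the CPh2OMe group, so the (R)-catalyst gives the 2R aldehyde (future C6) in high ee.

**Step 3**
Reactants: 5
Product: 6, (4R)-4-prenylcyclohex-2-en-1-one
Conditions: LiOH, i-PrOH, rt
Reagents that add atoms: none
Why: Intramolecular aldol condensation of the methyl ketone onto the aldehyde closes the six-membered ring, and the mild base and short time preserve the γ-stereocentre.

**Step 4**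
Reactants: 6, 7 (methyllithium, used as Me2CuLi)
Product: 8, (4R)-3-methyl-4-prenylcyclohex-2-en-1-one
Conditions: Me2CuLi (7, CuI), Et2O, −78 °C; then PhS(Cl)=N-t-Bu, THF, −78 °C
Reagents that add atoms: methyllithium, [Li]C
Why: Gilman conjugate addition is followed by one-pot Mukaiyama dehydrogenation of the regiodefined enolate (sulfenylation anti to the new methyl, then syn-elimination of C3–H), which restores the enone with C4 untouched.

**Step 5**
Reactants: 8, 9 (prenyl bromide)
Product: 10, (4S,6S)-3-methyl-4,6-diprenylcyclohex-2-en-1-one (4,6-trans; C4 changes descriptor only through CIP ranking)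
Conditions: LDA, THF, −78 °C; 9, −78 → −30 °C
Reagents that add atoms: prenyl bromide, CC(C)=CCBr
Why: In this kinetic α'-enolate alkylation the C4 prenyl is pseudoaxial (A1,2 strain with C3-Me) and blocks its own face, so the electrophile enters anti and gives the trans isomer (future C8), which is also the more stable one (C6 equatorial).

**Step 6**
Reactants: 10, 11 (5-bromo-2-methylpent-2-ene, as its Grignard reagent), 12 (TMSCl)
Product: 13, {[(3R,4S,6S)-3-methyl-3-homoprenyl-4,6-diprenylcyclohex-1-en-1-yl]oxy}trimethylsilane
Conditions: homoprenylMgBr (11, Mg, THF), CuBr·SMe2, TMSCl, HMPA, THF, −78 → −40 °C; Et3N, cold NaHCO3 work-up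
Reagents that add atoms: 5-bromo-2-methylpent-2-ene, CC(C)=CCCBr; chlorotrimethylsilane, C[Si](C)(C)Cl
Why: TMSCl-accelerated cuprate 1,4-addition occurs axially, anti to the pseudoaxial C4 prenyl, setting the quaternary centre (homoprenyl trans and Me cis to that prenyl) and trapping the Δ1,2 silyl enol ether regiospecifically.

**Step 7** (key step, part 1)
Reactants: 13, 14 (dichloroacetyl chloride)
Product: 15, (2S,4S,5R)-8,8-dichloro-5-methyl-5-homoprenyl-2,4-diprenyl-1-(trimethylsilyloxy)bicyclo[4.2.0]octan-7-one (cis-fused; the face at C1/C6 is irrelevant)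
Conditions: 14, Et3N, hexanes, 0 °C → rt
Reagents that add atoms: dichloroacetyl chloride, ClC(Cl)C(Cl)=O (reacts as dichloroketene)
Why: In this ketene/enol-ether [2+2] cycloaddition the nucleophilic β-carbon bonds to the ketene carbonyl carbon so CCl2 ends on the siloxy carbon, and Et3N-generated dichloroketene reacts with the electron-rich enol ether but not with unactivated trisubstituted alkenes.

**Step 8**
Reactants: 15
Product: 16, (2S,4S,5R)-5-methyl-5-homoprenyl-2,4-diprenyl-1-(trimethylsilyloxy)bicyclo[4.2.0]octan-7-one
Conditions: Zn dust, AcOH–THF, 0 °C → rt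
Reagents that add atoms: none
Why: Zinc reductively dechlorinates the α,α-dichloroketone, removing the CCl2 carbanion-stabilising group that would otherwise steer ring opening toward a dichloroacetyl ketone, and any prematurely desilylated material converges in step 9.

**Step 9** (key step, part 2)
Reactants: 16
Product: 17, (5S,6S,8S)-5-methyl-5-homoprenyl-6,8-diprenylcyclooctane-1,3-dione (same spatial arrangement as the target; the C5 descriptor differs only by CIP ranking)
Conditions: AcOH–H2O (1:2), i-PrOH, 80 °C
Reagents that add atoms: none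
Why: Desilylation and retro-aldol (de Mayo-type) fragmentation break the most substituted, most strained ring-fusion bond via the more substituted enol, as in the established cyclopentanone → cycloheptane-1,3-dione ring expansion, so both fusion centres vanish while C5, C6 and C8 are untouched.

**Step 10**
Reactants: 17, 9 (prenyl bromide)
Product: 18, (5S,6S,8S)-5-methyl-5-homoprenyl-2,6,8-triprenylcyclooctane-1,3-dione (C2 labile, keto/enol mixture)
Conditions: 9 (1.05 equiv), K2CO3, acetone, rt
Reagents that add atoms: prenyl bromide, CC(C)=CCBr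
Why: C-alkylation of the 1,3-diketonate with a soft allylic bromide takes place at C2, the only strongly acidic site, and C8 is protected from epimerisation because the dione is present as its enolate.

**Step 11**
Reactants: 18, 19 (isobutyraldehyde)
Product: 20, (5R,6S,8S)-4-(1-hydroxy-2-methylpropyl)-5-methyl-5-homoprenyl-2,6,8-triprenylcyclooctane-1,3-dione (mixture at C2, C4 and the carbinol carbon, all corrected later)
Conditions: LDA (2.3 equiv), THF, −78 → 0 °C; 19, −78 °C; AcOH quench
Reagents that add atoms: isobutyraldehyde, CC(C)C=O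
Why: In this Hauser/Weiler-type 1,3-dicarbonyl dianion γ-aldol, the second deprotonation takes the C4 methylene rather than the C8 methine, and the dianion reacts only at its γ-carbon.

**Step 12**
Reactants: 20, 21 (2-(phenylsulfonyl)-3-phenyloxaziridine)
Product: 22, (2R,5R,6S,8S)-2-hydroxy-4-(1-hydroxy-2-methylpropyl)-5-methyl-5-homoprenyl-2,6,8-triprenylcyclooctane-1,3-dione
Conditions: NaHMDS (1.05 equiv), THF, −78 °C; 21; AcOH quench at −78 °C
Reagents that add atoms: Davis oxaziridine, O=S(=O)(c1ccccc1)N1OC1c1ccccc1 (adds O)
Why: Davis enolate hydroxylation is chemoselective over the four alkenes, and in the conformer that keeps the C6 and C8 prenyls pseudo-equatorial, the C5–C7 bridge and the inward homoprenyl chain cover one face of the C1–C2–C3 enolate, so oxygen arrives on the open peripheral (Re) face to give 2R, with any 2-epimer being a separable diastereomer.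

**Step 13**
Reactants: 22
Product: 23, hyphenrone F, (2R,4R,5R,6S,8S)-2-hydroxy-5-methyl-5-homoprenyl-4-(2-methylpropanoyl)-2,6,8-triprenylcyclooctane-1,3-dione
Conditions: Dess–Martin periodinane (1.2 equiv), NaHCO3, CH2Cl2, 0 °C → rt; then cat. Et3N, CH2Cl2, rt
Reagents that add atoms: none
Why: Dess–Martin oxidation converts only the secondary alcohol, and the resulting β-diketone C4–H equilibrates through its enol to the more stable 4R epimer (isobutyryl anti to the C5 homoprenyl chain), under a base far too weak to touch C8.

**Compound list**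
1 | 2-methylbut-3-en-2-ol | CC(C)(O)C=C | starting material
2 | ethyl vinyl ether | C=COCC | starting material
3 | 5-methylhex-4-enal | CC(C)=CCCC=O | intermediate
4 | methyl vinyl ketone | CC(=O)C=C | starting material
5 | (2R)-5-methyl-2-(3-oxobutyl)hex-4-enal | O=C[C@@H](CC=C(C)C)CCC(C)=O | intermediate
6 | (4R)-4-prenylcyclohex-2-en-1-one | C1=CC(=O)CC[C@@H]1CC=C(C)C | intermediate
7 | methyllithium | [Li]C | starting material (reagent)
8 | (4R)-3-methyl-4-prenylcyclohex-2-en-1-one | CC1=CC(=O)CC[C@@H]1CC=C(C)C | intermediate
9 | prenyl bromide | CC(C)=CCBr | starting material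
10 | (4S,6S)-3-methyl-4,6-diprenylcyclohex-2-en-1-one | CC1=CC(=O)[C@@H](CC=C(C)C)C[C@@H]1CC=C(C)C | intermediate
11 | 5-bromo-2-methylpent-2-ene | CC(C)=CCCBr | starting material
12 | chlorotrimethylsilane | C[Si](C)(C)Cl | starting material (reagent)
13 | (3R,4S,6S)-silyl enol ether | CC(C)=CCC[C@]1(C)[C@@H](CC=C(C)C)C[C@H](CC=C(C)C)C(O[Si](C)(C)C)=C1 | intermediate
14 | dichloroacetyl chloride | ClC(Cl)C(Cl)=O | starting material
15 | (2S,4S,5R)-8,8-dichloro-1-siloxybicyclo[4.2.0]octan-7-one (cis-fused, C1/C6 undefined) | CC(C)=CCC[C@]1(C)[C@@H](CC=C(C)C)C[C@H](CC=C(C)C)C2(O[Si](C)(C)C)C(Cl)(Cl)C(=O)C12 | intermediate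
16 | (2S,4S,5R)-1-siloxybicyclo[4.2.0]octan-7-one (cis-fused, C1/C6 undefined) | CC(C)=CCC[C@]1(C)[C@@H](CC=C(C)C)C[C@H](CC=C(C)C)C2(O[Si](C)(C)C)CC(=O)C12 | intermediate
17 | (5S,6S,8S)-5-methyl-5-homoprenyl-6,8-diprenylcyclooctane-1,3-dione | CC(C)=CCC[C@]1(C)[C@@H](CC=C(C)C)C[C@H](CC=C(C)C)C(=O)CC(=O)C1 | intermediate
18 | (5S,6S,8S)-2,6,8-triprenyl dione (C2 labile) | CC(C)=CCC[C@]1(C)[C@@H](CC=C(C)C)C[C@H](CC=C(C)C)C(=O)C(CC=C(C)C)C(=O)C1 | intermediate
19 | isobutyraldehyde | CC(C)C=O | starting material
20 | (5R,6S,8S)-C4 γ-aldol adduct (C2, C4, carbinol undefined) | CC(C)=CCC[C@]1(C)[C@@H](CC=C(C)C)C[C@H](CC=C(C)C)C(=O)C(CC=C(C)C)C(=O)C1C(O)C(C)C | intermediate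
21 | 2-(phenylsulfonyl)-3-phenyloxaziridine | O=S(=O)(c1ccccc1)N1OC1c1ccccc1 | starting material (reagent)
22 | (2R,5R,6S,8S)-2-hydroxy aldol adduct (C4, carbinol undefined) | CC(C)=CCC[C@]1(C)[C@@H](CC=C(C)C)C[C@H](CC=C(C)C)C(=O)[C@](O)(CC=C(C)C)C(=O)C1C(O)C(C)C | intermediate
23 | hyphenrone F | CC(C)=CCC[C@]1(C)[C@@H](CC=C(C)C)C[C@H](CC=C(C)C)C(=O)[C@](O)(CC=C(C)C)C(=O)[C@H]1C(=O)C(C)C | target

**Total steps:** 13. **Longest linear sequence:** 13 (fully linear; every coupling partner is commercial).

**Three steps most likely to fail**
1. **Step 7, together with the direction of ring opening in step 9.** The enol-ether carbon that must bond first is neopentyl, so simple C-acylation with silyl transfer may compete. The cyclobutanol could also open its other bond and give a 2-acetylcyclohexanone.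
   Fallback: insert the C2 unit into the other, unhindered α-bond.
   - Omit step 5 and trap the cuprate enolate of 8 with isobutyraldehyde (three-component coupling), then protect as the TBS ether.
   - Form the kinetic Δ1,6 TMS enol ether and carry out the ketene insertion there, so the old carbonyl becomes C3.
   - Introduce the C8 and C2 prenyl groups afterwards by γ- then α-alkylation of the dione dianion.
2. **Step 11.** The γ-aldol occurs at a neopentyl carbon. Deprotonation at C8 or enolisation of the aldehyde may compete.
   Fallback: change both the order and the bond-forming mode.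
   - Hydroxylate C2 of 18 first and protect the alcohol as its TES ether, so that C3 can enolise only toward C4.
   - Acylate C4 directly by soft enolisation (MgBr2·OEt2, i-Pr2NEt, N-isobutyrylbenzotriazole).
   - This removes the aldol and oxidation steps.
3. **Step 12.** The risks are facial selectivity at C2 and base lability of the α-ketol (ring contraction or retro-Claisen).
   Fallback: reverse the order of bond formation at C2.
   - Oxidise dione 17 to its 2-acyloxy derivative first.
   - Form the C2–prenyl bond by Pd-catalysed allylic alkylation with a chiral Trost-type ligand.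
   - The same substrate bias then gives the opposite C2 epimer, and the ligand adds reagent control.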